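**Retrosynthetic overview**
1. Target ⇒ O‑sulfation and ester hydrolysis of the cis‑decalin hydroxy dienoate.
2. Both rings form in one step. The cis‑decalin comes from an intramolecular [4+2] of the complete, unprotected linear C18 hexaene ester (bonds C7–C12 and C6–C15). The diene is C12–C15 (12Z,14E) and the dienophile is the distal 6E alkene of the 2,4,6‑trienoate, mirroring the presumed polyketide cyclisation. C8 and C9 control the four new stereocentres.
3. Hexaene ⇒ Heck union at C5–C6 of an iodo‑dienoate with a terminal alkene.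
4. C8–C9 ⇒ catalytic asymmetric anti‑crotylboration of a (Z,E,E)‑trienal.
5. Trienal ⇒ Z‑selective Wittig (C12=C13) and E‑selective Wittig (C14=C15), starting from tiglaldehyde.

Assumption: the target is wanted as drawn, with a free carboxylic acid and a hydrogen sulfate, not as a salt. Atoms carry polyketide numbers, C1 (carboxyl) to C18 (terminal CH3). Decalin positions 1/2/3/4/4a/5/6/7/8/8a correspond to C6/15/14/13/12/11/10/9/8/7.

**Step 1**
Reactants: 1 (E)-2-methylbut-2-enal (tiglaldehyde); 2 2-(triphenylphosphoranylidene)propanal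
Product: 3 (2E,4E)-2,4-dimethylhexa-2,4-dienal
Conditions: PhMe, 110 °C, 24 h
Reagents that add atoms: 2-(triphenylphosphoranylidene)propanal (2), CC(C=O)=P(c1ccccc1)(c1ccccc1)c1ccccc1
Why: Wittig olefination with a formyl‑stabilised ylide gives the E trisubstituted alkene (C14=C15, chain trans), and the product dienal is too hindered and deactivated to be homologated a second time at a useful rate.

**Step 2**
Reactants: 3 (2E,4E)-2,4-dimethylhexa-2,4-dienal; 4 [3-(ethoxycarbonyl)propyl]triphenylphosphonium bromide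
Product: 6 ethyl (4Z,6E,8E)-6,8-dimethyldeca-4,6,8-trienoate, via phosphonium ylide 5 (not isolated)
Conditions: 4, NaHMDS, THF, 0 °C; then 3, −78 °C → rt
Reagents that add atoms: [3-(ethoxycarbonyl)propyl]triphenylphosphonium bromide (4), CCOC(=O)CCC[P+](c1ccccc1)(c1ccccc1)c1ccccc1.[Br-]
Why: Wittig olefination of a non‑stabilised ylide under lithium‑free conditions runs through the kinetically favoured cis‑oxaphosphetane and sets the 12Z alkene (typically ≥10:1) without touching the two E alkenes or the ester.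

**Step 3**
Reactants: 6 ethyl (4Z,6E,8E)-6,8-dimethyldeca-4,6,8-trienoate
Product: 8 (4Z,6E,8E)-6,8-dimethyldeca-4,6,8-trienal, via diisobutylaluminium hemiacetal 7 (not isolated)
Conditions: DIBAL‑H (1.05 equiv), CH2Cl2, −78 °C; aq. Rochelle salt
Reagents that add atoms: none
Why: In this DIBAL‑H partial reduction the tetrahedral aluminium hemiacetal is stable at −78 °C and collapses to the aldehyde only on work‑up, and the unactivated triene is inert to DIBAL‑H at this temperature.

**Step 4**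
Reactants: 8 (4Z,6E,8E)-6,8-dimethyldeca-4,6,8-trienal; 9 (E)-crotylboronic acid pinacol ester
Product: 11 (3R,4S,7Z,9E,11E)-3,9,11-trimethyltrideca-1,7,9,11-tetraen-4-ol, via pinacol borate ester 10 (not isolated)
Conditions: (R)-TRIP (5 mol %), 4 Å MS, PhMe, −30 °C; aq. NaHCO3
Reagents that add atoms: (E)-crotylboronic acid pinacol ester (9), C/C=C/CB1OC(C)(C)C(C)(C)O1
Why: Chiral‑phosphoric‑acid‑catalysed asymmetric crotylboration runs through a closed Zimmerman–Traxler chair in which the E‑crotyl geometry gives the anti 8‑Me/9‑OH relationship and (R)-TRIP, hydrogen‑bonded to the pseudoaxial boronate oxygen and the formyl H, directs attack to the Re face of 8, giving 9S and therefore 8R.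

**Step 5**
Reactants: 12 ethyl (E)-4-oxobut-2-enoate; 13 iodoform
Product: 15 ethyl (2E,4E)-5-iodopenta-2,4-dienoate, via iodomethylidene dichromium reagent 14 (not isolated)
Conditions: CrCl2 (6 equiv), CHI3 (2 equiv), THF, 0 °C, dark
Reagents that add atoms: iodoform (13), IC(I)I
Why: In the Takai olefination the gem‑dichromium species adds to the aldehyde and eliminates to the E alkenyl iodide, the enoate is not reduced by Cr(II) at 0 °C, and the minor 4Z isomer is removed by chromatography.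

**Step 6**
Reactants: 11 (3R,4S,7Z,9E,11E)-3,9,11-trimethyltrideca-1,7,9,11-tetraen-4-ol; 15 ethyl (2E,4E)-5-iodopenta-2,4-dienoate
Product: 16 ethyl (2E,4E,6E,8R,9S,12Z,14E,16E)-9-hydroxy-8,14,16-trimethyloctadeca-2,4,6,12,14,16-hexaenoate
Conditions: Pd(OAc)2 (10 mol %), n‑Bu4NCl, K2CO3, DMF, 35 °C, dark
Reagents that add atoms: ethyl (2E,4E)-5-iodopenta-2,4-dienoate (15), CCOC(=O)/C=C/C=C/I
Why: In this Mizoroki–Heck reaction (Jeffery conditions) the dienyl‑Pd species forms with retention, adds syn to the CH2 terminus of the only monosubstituted alkene (the internal triene alkenes insert far more slowly), and syn β‑H elimination of the now allylic C6–H gives the conjugated 6E alkene, while carbonate removes HPdI quickly so that 12Z, C8 and C9 stay untouched.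

**Step 7**
Reactants: 16 ethyl (2E,4E,6E,8R,9S,12Z,14E,16E)-9-hydroxy-8,14,16-trimethyloctadeca-2,4,6,12,14,16-hexaenoate
Product: 19 ethyl (2E,4E)-5-[(1S,2R,4aS,7S,8R,8aR)-2-[(2E)-but-2-en-2-yl]-7-hydroxy-3,8-dimethyl-1,2,4a,5,6,7,8,8a-octahydronaphthalen-1-yl]penta-2,4-dienoate, via hexaene aluminium alkoxide 17 (not isolated), via cycloadduct aluminium alkoxide 18 (not isolated)
Conditions: Me2AlCl (2.5 equiv), CH2Cl2 (5 mM), −78 → −10 °C; aq. Rochelle salt
Reagents that add atoms: none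
Why: In this Lewis‑acid‑promoted type‑1 intramolecular Diels–Alder reaction one Me2AlCl caps O9 as a bulky alkoxide (and scavenges protons) while a second lowers the trienoate LUMO (largest coefficient at C7) and the 14‑methyl group removes the usual s‑trans preference of a Z‑diene, so that the four‑carbon tether permits only C7–C12/C6–C15 closure, the 12Z geometry (tether inside) permits only the cis‑fused transition state with C8 exo and the dienoate arm endo (H7, H12, C5 and the 14E‑outside butenyl group all on one face, i.e. 6S,7R,12S,15R), and the face is fixed by the chair tether in which C6 is axial, which forces O9 equatorial (8‑Me axial, anti to C6) because the other face would place O9 syn‑diaxial to C6.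

**Step 8**
Reactants: 19 ethyl (2E,4E)-5-[(1S,2R,4aS,7S,8R,8aR)-2-[(2E)-but-2-en-2-yl]-7-hydroxy-3,8-dimethyl-1,2,4a,5,6,7,8,8a-octahydronaphthalen-1-yl]penta-2,4-dienoate
Product: 22 (2E,4E)-5-[(1S,2R,4aS,7S,8R,8aR)-2-[(2E)-but-2-en-2-yl]-3,8-dimethyl-7-(sulfooxy)-1,2,4a,5,6,7,8,8a-octahydronaphthalen-1-yl]penta-2,4-dienoic acid (CNP0450810.2), via pyridinium sulfate ester 20 (not isolated), via dilithium sulfate carboxylate 21 (not isolated)
Conditions: SO3·py, pyridine, rt; then LiOH, THF–MeOH–H2O, rt; then 1 M HCl, 0 °C, pH 1–2, C18 desalting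
Reagents that add atoms: sulfur trioxide–pyridine complex, [O-]S(=O)(=O)[n+]1ccccc1; lithium hydroxide, [Li+].[OH-]
Why: O‑sulfation of the secondary alcohol with mild SO3·pyridine (retention at C9, alkenes untouched) is followed by saponification of the dienoate, to which sulfate monoester anions are inert, and by cold acidification to the neutral form, with no stereocentre involved.

**Compound list**
1 | (E)-2-methylbut-2-enal | C/C=C(\C)C=O | starting material
2 | 2-(triphenylphosphoranylidene)propanal | CC(C=O)=P(c1ccccc1)(c1ccccc1)c1ccccc1 | starting material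
3 | (2E,4E)-2,4-dimethylhexa-2,4-dienal | C/C=C(\C)/C=C(\C)C=O | intermediate
4 | [3-(ethoxycarbonyl)propyl]triphenylphosphonium bromide | CCOC(=O)CCC[P+](c1ccccc1)(c1ccccc1)c1ccccc1.[Br-] | starting material
5 | ethyl 4-(triphenylphosphoranylidene)butanoate (ylide) | CCOC(=O)CCC=P(c1ccccc1)(c1ccccc1)c1ccccc1 | intermediate
6 | ethyl (4Z,6E,8E)-6,8-dimethyldeca-4,6,8-trienoate | C/C=C(\C)/C=C(\C)/C=C\CCC(=O)OCC | intermediate
7 | {[(4Z,6E,8E)-1-ethoxy-6,8-dimethyldeca-4,6,8-trien-1-yl]oxy}diisobutylalane | C/C=C(\C)/C=C(\C)/C=C\CCC(OCC)O[Al](CC(C)C)CC(C)C | intermediate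
8 | (4Z,6E,8E)-6,8-dimethyldeca-4,6,8-trienal | C/C=C(\C)/C=C(\C)/C=C\CCC=O | intermediate
9 | (E)-crotylboronic acid pinacol ester | C/C=C/CB1OC(C)(C)C(C)(C)O1 | starting material
10 | 2-{[(3R,4S,7Z,9E,11E)-3,9,11-trimethyltrideca-1,7,9,11-tetraen-4-yl]oxy}-4,4,5,5-tetramethyl-1,3,2-dioxaborolane | C/C=C(\C)/C=C(\C)/C=C\CC[C@H](OB1OC(C)(C)C(C)(C)O1)[C@H](C)C=C | intermediate
11 | (3R,4S,7Z,9E,11E)-3,9,11-trimethyltrideca-1,7,9,11-tetraen-4-ol | C/C=C(\C)/C=C(\C)/C=C\CC[C@H](O)[C@H](C)C=C | intermediate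
12 | ethyl (E)-4-oxobut-2-enoate | CCOC(=O)/C=C/C=O | starting material
13 | iodoform | IC(I)I | starting material
14 | (iodomethanediyl)bis(dichlorochromium(III)) | IC([Cr](Cl)Cl)[Cr](Cl)Cl | intermediate
15 | ethyl (2E,4E)-5-iodopenta-2,4-dienoate | CCOC(=O)/C=C/C=C/I | intermediate
16 | ethyl (2E,4E,6E,8R,9S,12Z,14E,16E)-9-hydroxy-8,14,16-trimethyloctadeca-2,4,6,12,14,16-hexaenoate | C/C=C(\C)/C=C(\C)/C=C\CC[C@H](O)[C@H](C)/C=C/C=C/C=C/C(=O)OCC | intermediate
17 | O9‑chloro(methyl)aluminium alkoxide of 16 | C/C=C(\C)/C=C(\C)/C=C\CC[C@H](O[Al](C)Cl)[C@H](C)/C=C/C=C/C=C/C(=O)OCC | intermediate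
18 | O9‑chloro(methyl)aluminium alkoxide of 19 | C/C=C(\C)[C@@H]1C(C)=C[C@H]2CC[C@H](O[Al](C)Cl)[C@H](C)[C@H]2[C@@H]1/C=C/C=C/C(=O)OCC | intermediate
19 | ethyl (2E,4E)-5-[(1S,2R,4aS,7S,8R,8aR)-2-[(2E)-but-2-en-2-yl]-7-hydroxy-3,8-dimethyl-1,2,4a,5,6,7,8,8a-octahydronaphthalen-1-yl]penta-2,4-dienoate | C/C=C(\C)[C@@H]1C(C)=C[C@H]2CC[C@H](O)[C@H](C)[C@H]2[C@@H]1/C=C/C=C/C(=O)OCC | intermediate
20 | pyridinium salt of the 7‑O‑sulfate of 19 | C/C=C(\C)[C@@H]1C(C)=C[C@H]2CC[C@H](OS(=O)(=O)[O-])[C@H](C)[C@H]2[C@@H]1/C=C/C=C/C(=O)OCC.c1cc[nH+]cc1 | intermediate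
21 | dilithium salt of 22 | C/C=C(\C)[C@@H]1C(C)=C[C@H]2CC[C@H](OS(=O)(=O)[O-])[C@H](C)[C@H]2[C@@H]1/C=C/C=C/C(=O)[O-].[Li+].[Li+] | intermediate
22 | (2E,4E)-5-[(1S,2R,4aS,7S,8R,8aR)-2-[(2E)-but-2-en-2-yl]-3,8-dimethyl-7-(sulfooxy)-1,2,4a,5,6,7,8,8a-octahydronaphthalen-1-yl]penta-2,4-dienoic acid | C/C=C(\C)[C@@H]1C(C)=C[C@H]2CC[C@H](OS(=O)(=O)O)[C@H](C)[C@H]2[C@@H]1/C=C/C=C/C(=O)O | target

**Step count:** 8 steps in total. The longest linear sequence is 7 steps (1, 2, 3, 4, 6, 7, 8). No protecting groups are used.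

**Steps most likely to fail**

**Step 7 (cycloaddition of the full hexaene).**
- The dienophile is activated only vinylogously.
- The C4–C7 part of the trienoate can itself act as a diene toward C12=C13, which would give the Cope‑related regioisomer.
- The facial bias rests on an estimated 1.5–2 kcal/mol.
- The Lewis acid may erode the 12Z geometry.

The fallback abandons the full‑length dienophile and cyclises a truncated enal. It sets out from 8 and comes back at 19. Commercial (S)-but-3-yn-2-ol is mesylated to (S)-but-3-yn-2-yl methanesulfonate F1. Marshall allenylzinc addition of F1 to 8 (Pd(OAc)2/PPh3 cat., Et2Zn, THF, −20 °C; net inversion at the propargylic carbon, anti‑selective) gives (3R,4S,7Z,9E,11E)-3,9,11-trimethyltrideca-7,9,11-trien-1-yn-4-ol F2. Hydrozirconation (Cp2Zr(H)Cl, 2.2 equiv), n‑BuNC insertion and aqueous AcOH convert the alkyne into (2E,4R,5S,8Z,10E,12E)-5-hydroxy-4,10,12-trimethyltetradeca-2,8,10,12-tetraenal F3. This enal has no acceptor‑side diene and is a much stronger dienophile. Its Z‑diene Diels–Alder reaction (Me2AlCl, −78 °C, or 60–80 °C thermally) gives (1S,2R,4aS,7S,8R,8aS)-2-[(2E)-but-2-en-2-yl]-7-hydroxy-3,8-dimethyl-1,2,4a,5,6,7,8,8a-octahydronaphthalene-1-carbaldehyde F4. Horner–Wadsworth–Emmons extension with triethyl 4‑phosphonocrotonate/LiHMDS then delivers 19.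

**Step 6 (Heck union).**
- The alkene is unactivated, so branched insertion is possible.
- β‑H elimination could go toward C8.
- Pd–H species could isomerise the 12Z triene.

The fallback replaces C–H alkenylation by a stereoretentive cross‑coupling. It sets out from 8 and comes back at 16. The alkynol F2, made from 8 as described above, is hydroborated (HBpin, cat. Cp2Zr(H)Cl, Et3N; the O–B bond is cleaved on work‑up). This gives (1E,3R,4S,7Z,9E,11E)-3,9,11-trimethyl-1-(4,4,5,5-tetramethyl-1,3,2-dioxaborolan-2-yl)trideca-1,7,9,11-tetraen-4-ol F5. Suzuki–Miyaura coupling of F5 with 15 (Pd(PPh3)4, aq. K3PO4, THF, rt) gives 16 without any Pd–H intermediate.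

**Step 2 (Z‑selective Wittig).**
- The Z:E ratio may be insufficient, and the non‑polar triene isomers are hard to separate.
- Every E contaminant ends up as a wrong decalin diastereomer.

The fallback sets the Z alkene by alkyne semireduction. It sets out from 3 and comes back at 8, so step 3 is bypassed as well. Corey–Fuchs reaction (CBr4, PPh3) gives (3E,5E)-1,1-dibromo-3,5-dimethylhepta-1,3,5-triene F6. Treatment with n‑BuLi (2.1 equiv), then 2-(2-bromoethyl)-1,3-dioxolane/DMPU, gives 2-[(5E,7E)-5,7-dimethylnona-5,7-dien-3-yn-1-yl]-1,3-dioxolane F7. Zn(Cu/Ag) reduction in MeOH–H2O gives 2-[(3Z,5E,7E)-5,7-dimethylnona-3,5,7-trien-1-yl]-1,3-dioxolane F8. PPTS in wet acetone then releases 8.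

**Further compounds**
F1 | step 7 | (S)-but-3-yn-2-yl methanesulfonate | C[C@H](OS(C)(=O)=O)C#C
F2 | step 7 | (3R,4S,7Z,9E,11E)-3,9,11-trimethyltrideca-7,9,11-trien-1-yn-4-ol | C/C=C(\C)/C=C(\C)/C=C\CC[C@H](O)[C@H](C)C#C
F3 | step 7 | (2E,4R,5S,8Z,10E,12E)-5-hydroxy-4,10,12-trimethyltetradeca-2,8,10,12-tetraenal | C/C=C(\C)/C=C(\C)/C=C\CC[C@H](O)[C@H](C)/C=C/C=O
F4 | step 7 | (1S,2R,4aS,7S,8R,8aS)-2-[(2E)-but-2-en-2-yl]-7-hydroxy-3,8-dimethyl-1,2,4a,5,6,7,8,8a-octahydronaphthalene-1-carbaldehyde | C/C=C(\C)[C@@H]1C(C)=C[C@H]2CC[C@H](O)[C@H](C)[C@H]2[C@@H]1C=O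
F5 | step 6 | (1E,3R,4S,7Z,9E,11E)-3,9,11-trimethyl-1-(4,4,5,5-tetramethyl-1,3,2-dioxaborolan-2-yl)trideca-1,7,9,11-tetraen-4-ol | C/C=C(\C)/C=C(\C)/C=C\CC[C@H](O)[C@H](C)/C=C/B1OC(C)(C)C(C)(C)O1
F6 | step 2 | (3E,5E)-1,1-dibromo-3,5-dimethylhepta-1,3,5-triene | C/C=C(\C)/C=C(\C)C=C(Br)Br
F7 | step 2 | 2-[(5E,7E)-5,7-dimethylnona-5,7-dien-3-yn-1-yl]-1,3-dioxolane | C/C=C(\C)/C=C(\C)C#CCCC1OCCO1
F8 | step 2 | 2-[(3Z,5E,7E)-5,7-dimethylnona-3,5,7-trien-1-yl]-1,3-dioxolane | C/C=C(\C)/C=C(\C)/C=C\CCC1OCCO1
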